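**Retrosynthetic overview**
1. Target 16 comes from its 2,4-di-O-benzyl ether 15 by hydrogenolysis; the ring-A CO2H is unmasked from an aryl aldehyde (Pinnick), so no carboxyl protecting group is needed.
2. The two aryl-ester (depside) bonds are cut in turn: ring C–ring B first, then ring B–ring A. Each is made by TFAA-mediated acylation of the non-chelated 4-OH of a 2,4-dihydroxybenzaldehyde.
3. After each coupling the remaining chelated 2-OH is methylated and the CHO is oxidised to the next acid (iterative couple / methylate / oxidise).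
4. All three rings come from one building block, 1: ring C is 1 benzylated and oxidised, ring B is 1 with CHO reduced to CH3 and then re-formylated, ring A is 1 itself.
5. No ring is constructed; the rings are incorporated in the order C, B, A.

Assumption: the target has no stereocentre (achiral tridepside), so no stereocontrol is needed and no step creates a stereocentre; 2,4-dihydroxy-3,6-dimethylbenzaldehyde is taken as a catalogue compound.

**Route**

Step 1
Reactants: 1 2,4-dihydroxy-3,6-dimethylbenzaldehyde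
Product: 2 2,4-bis(benzyloxy)-3,6-dimethylbenzaldehyde
Conditions: BnBr (2.5 equiv), K2CO3, DMF, 70 °C
Reagents that add atoms: benzyl bromide, BrCc1ccccc1
Why: Double Williamson etherification; warm K2CO3/DMF also ionises the hydrogen-bonded 2-OH, and both phenoxides are O-benzylated to protect ring C.

Step 2
Reactants: 2 2,4-bis(benzyloxy)-3,6-dimethylbenzaldehyde
Product: 3 2,4-bis(benzyloxy)-3,6-dimethylbenzoic acid
Conditions: NaClO2, NaH2PO4, 2-methyl-2-butene, t-BuOH/THF/H2O, rt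
Reagents that add atoms: sodium chlorite, [Na+].[O-]Cl=O
Why: Pinnick oxidation converts the hindered aryl aldehyde to the acid under buffered conditions that spare benzyl ethers, with the alkene trapping HOCl before it chlorinates the ring.

Step 3
Reactants: 1 2,4-dihydroxy-3,6-dimethylbenzaldehyde
Product: 5 2,4,5-trimethylbenzene-1,3-diol, via benzylic alcohol 4 (not isolated)
Conditions: H2 (1 atm), 10% Pd/C, AcOH, cat. HCl, rt
Reagents that add atoms: none
Why: Catalytic hydrogenation reduces the CHO to the o,p-dihydroxybenzyl alcohol, whose electron-rich benzylic C–O bond is hydrogenolysed under acid to the C-methyl group of ring B.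

Step 4
Reactants: 5 2,4,5-trimethylbenzene-1,3-diol
Product: 7 2,4-dihydroxy-3,5,6-trimethylbenzaldehyde, via aryl iminium chloride 6 (not isolated)
Conditions: POCl3, DMF, 0 °C → rt; then H2O, 60 °C
Reagents that add atoms: N,N-dimethylformamide, CN(C)C=O; water, O
Why: Vilsmeier–Haack formylation attacks the only unsubstituted position of the activated resorcinol (ortho to one OH, para to the other), and hydrolysis of the iminium salt gives the aldehyde.

Step 5
Reactants: 3 2,4-bis(benzyloxy)-3,6-dimethylbenzoic acid; 7 2,4-dihydroxy-3,5,6-trimethylbenzaldehyde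
Product: 9 4-formyl-3-hydroxy-2,5,6-trimethylphenyl 2,4-bis(benzyloxy)-3,6-dimethylbenzoate, via mixed trifluoroacetic anhydride 8 (not isolated)
Conditions: TFAA, toluene, rt
Reagents that add atoms: none
Why: Mixed-anhydride esterification (classical TFAA depside coupling); the 2,6-disubstituted acid reacts through a small acylium-like species at the free 4-OH, while the 2-OH is held in a hydrogen bond to the CHO and stays untouched.

Step 6
Reactants: 9 4-formyl-3-hydroxy-2,5,6-trimethylphenyl 2,4-bis(benzyloxy)-3,6-dimethylbenzoate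
Product: 10 4-formyl-3-methoxy-2,5,6-trimethylphenyl 2,4-bis(benzyloxy)-3,6-dimethylbenzoate
Conditions: MeI, K2CO3, DMF, rt
Reagents that add atoms: iodomethane, CI
Why: Williamson O-methylation of the only remaining OH; the doubly ortho-substituted aryl ester is too hindered to be cleaved by carbonate at room temperature.

Step 7
Reactants: 10 4-formyl-3-methoxy-2,5,6-trimethylphenyl 2,4-bis(benzyloxy)-3,6-dimethylbenzoate
Product: 11 4-{[2,4-bis(benzyloxy)-3,6-dimethylbenzoyl]oxy}-2-methoxy-3,5,6-trimethylbenzoic acid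
Conditions: NaClO2, NaH2PO4, 2-methyl-2-butene, t-BuOH/THF/H2O, rt
Reagents that add atoms: sodium chlorite, [Na+].[O-]Cl=O
Why: Pinnick oxidation unmasks the ring-B carboxyl from the aldehyde without touching the aryl ester or the benzyl ethers.

Step 8
Reactants: 11 4-{[2,4-bis(benzyloxy)-3,6-dimethylbenzoyl]oxy}-2-methoxy-3,5,6-trimethylbenzoic acid; 1 2,4-dihydroxy-3,6-dimethylbenzaldehyde
Product: 13 4-formyl-3-hydroxy-2,5-dimethylphenyl 4-{[2,4-bis(benzyloxy)-3,6-dimethylbenzoyl]oxy}-2-methoxy-3,5,6-trimethylbenzoate, via mixed trifluoroacetic anhydride 12 (not isolated)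
Conditions: TFAA, toluene, rt
Reagents that add atoms: none
Why: Second mixed-anhydride (TFAA) esterification; again only the non-chelated 4-OH of 1 is acylated, and the existing aryl ester and benzyl ethers are stable to TFAA/TFA at room temperature.

Step 9
Reactants: 13 4-formyl-3-hydroxy-2,5-dimethylphenyl 4-{[2,4-bis(benzyloxy)-3,6-dimethylbenzoyl]oxy}-2-methoxy-3,5,6-trimethylbenzoate
Product: 14 4-formyl-3-methoxy-2,5-dimethylphenyl 4-{[2,4-bis(benzyloxy)-3,6-dimethylbenzoyl]oxy}-2-methoxy-3,5,6-trimethylbenzoate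
Conditions: MeI, K2CO3, DMF, rt
Reagents that add atoms: iodomethane, CI
Why: Williamson O-methylation of the single free (chelated) phenol; both aryl esters are 2,6-disubstituted benzoates and resist K2CO3.

Step 10
Reactants: 14 4-formyl-3-methoxy-2,5-dimethylphenyl 4-{[2,4-bis(benzyloxy)-3,6-dimethylbenzoyl]oxy}-2-methoxy-3,5,6-trimethylbenzoate
Product: 15 4-[(4-{[2,4-bis(benzyloxy)-3,6-dimethylbenzoyl]oxy}-2-methoxy-3,5,6-trimethylbenzoyl)oxy]-2-methoxy-3,6-dimethylbenzoic acid
Conditions: NaClO2, NaH2PO4, 2-methyl-2-butene, t-BuOH/THF/H2O, rt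
Reagents that add atoms: sodium chlorite, [Na+].[O-]Cl=O
Why: Pinnick oxidation gives the ring-A acid chemoselectively from the terminal aldehyde, leaving both aryl esters intact.

Step 11
Reactants: 15 4-[(4-{[2,4-bis(benzyloxy)-3,6-dimethylbenzoyl]oxy}-2-methoxy-3,5,6-trimethylbenzoyl)oxy]-2-methoxy-3,6-dimethylbenzoic acid
Product: 16 4-({4-[(2,4-dihydroxy-3,6-dimethylbenzoyl)oxy]-2-methoxy-3,5,6-trimethylbenzoyl}oxy)-2-methoxy-3,6-dimethylbenzoic acid (CNP0425440.0)
Conditions: H2 (1 atm), 10% Pd/C, EtOAc, rt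
Reagents that add atoms: none
Why: Pd-catalysed hydrogenolysis removes the two benzyl ethers under neutral conditions that leave aryl esters, methyl ethers and the acid untouched, giving the achiral target.

**Compound list**
1 | 2,4-dihydroxy-3,6-dimethylbenzaldehyde | O=Cc1c(O)c(C)c(O)cc1C | starting material
2 | 2,4-bis(benzyloxy)-3,6-dimethylbenzaldehyde | O=Cc1c(OCc2ccccc2)c(C)c(OCc2ccccc2)cc1C | intermediate
3 | 2,4-bis(benzyloxy)-3,6-dimethylbenzoic acid | OC(=O)c1c(OCc2ccccc2)c(C)c(OCc2ccccc2)cc1C | intermediate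
4 | 4-(hydroxymethyl)-2,5-dimethylbenzene-1,3-diol (benzylic alcohol) | OCc1c(O)c(C)c(O)cc1C | intermediate
5 | 2,4,5-trimethylbenzene-1,3-diol | Cc1c(O)c(C)c(O)cc1C | intermediate
6 | N-[(2,4-dihydroxy-3,5,6-trimethylphenyl)methylidene]-N-methylmethanaminium chloride (aryl iminium chloride) | C[N+](C)=Cc1c(O)c(C)c(O)c(C)c1C.[Cl-] | intermediate
7 | 2,4-dihydroxy-3,5,6-trimethylbenzaldehyde | O=Cc1c(O)c(C)c(O)c(C)c1C | intermediate
8 | 2,4-bis(benzyloxy)-3,6-dimethylbenzoic trifluoroacetic anhydride | O=C(OC(=O)C(F)(F)F)c1c(OCc2ccccc2)c(C)c(OCc2ccccc2)cc1C | intermediate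
9 | 4-formyl-3-hydroxy-2,5,6-trimethylphenyl 2,4-bis(benzyloxy)-3,6-dimethylbenzoate | O=Cc1c(O)c(C)c(OC(=O)c2c(OCc3ccccc3)c(C)c(OCc3ccccc3)cc2C)c(C)c1C | intermediate
10 | 4-formyl-3-methoxy-2,5,6-trimethylphenyl 2,4-bis(benzyloxy)-3,6-dimethylbenzoate | O=Cc1c(OC)c(C)c(OC(=O)c2c(OCc3ccccc3)c(C)c(OCc3ccccc3)cc2C)c(C)c1C | intermediate
11 | 4-{[2,4-bis(benzyloxy)-3,6-dimethylbenzoyl]oxy}-2-methoxy-3,5,6-trimethylbenzoic acid | OC(=O)c1c(OC)c(C)c(OC(=O)c2c(OCc3ccccc3)c(C)c(OCc3ccccc3)cc2C)c(C)c1C | intermediate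
12 | 4-{[2,4-bis(benzyloxy)-3,6-dimethylbenzoyl]oxy}-2-methoxy-3,5,6-trimethylbenzoic trifluoroacetic anhydride | O=C(OC(=O)C(F)(F)F)c1c(OC)c(C)c(OC(=O)c2c(OCc3ccccc3)c(C)c(OCc3ccccc3)cc2C)c(C)c1C | intermediate
13 | 4-formyl-3-hydroxy-2,5-dimethylphenyl 4-{[2,4-bis(benzyloxy)-3,6-dimethylbenzoyl]oxy}-2-methoxy-3,5,6-trimethylbenzoate | O=Cc1c(O)c(C)c(OC(=O)c2c(OC)c(C)c(OC(=O)c3c(OCc4ccccc4)c(C)c(OCc4ccccc4)cc3C)c(C)c2C)cc1C | intermediate
14 | 4-formyl-3-methoxy-2,5-dimethylphenyl 4-{[2,4-bis(benzyloxy)-3,6-dimethylbenzoyl]oxy}-2-methoxy-3,5,6-trimethylbenzoate | O=Cc1c(OC)c(C)c(OC(=O)c2c(OC)c(C)c(OC(=O)c3c(OCc4ccccc4)c(C)c(OCc4ccccc4)cc3C)c(C)c2C)cc1C | intermediate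
15 | 4-[(4-{[2,4-bis(benzyloxy)-3,6-dimethylbenzoyl]oxy}-2-methoxy-3,5,6-trimethylbenzoyl)oxy]-2-methoxy-3,6-dimethylbenzoic acid | OC(=O)c1c(OC)c(C)c(OC(=O)c2c(OC)c(C)c(OC(=O)c3c(OCc4ccccc4)c(C)c(OCc4ccccc4)cc3C)c(C)c2C)cc1C | intermediate
16 | 4-({4-[(2,4-dihydroxy-3,6-dimethylbenzoyl)oxy]-2-methoxy-3,5,6-trimethylbenzoyl}oxy)-2-methoxy-3,6-dimethylbenzoic acid (CNP0425440.0) | COc1c(C)c(OC(=O)c2c(C)c(C)c(OC(=O)c3c(C)cc(O)c(C)c3O)c(C)c2OC)cc(C)c1C(=O)O | target

**Totals**
Total step count: 11.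
Longest linear sequence: 9 steps (steps 1, 2, 5, 6, 7, 8, 9, 10, 11 from 1; the branch through steps 3 and 4 is equally long).

**Three steps most likely to fail**

Step 5 (esterification of a 2,6-disubstituted acid with a phenol that is flanked by two methyls and deactivated by a para CHO). The fallback sets out from 3 and comes back at 9. Acid 3 is converted with oxalyl chloride and catalytic DMF in CH2Cl2 into 2,4-bis(benzyloxy)-3,6-dimethylbenzoyl chloride F1. This isolated acid chloride is then used under basic instead of acidic conditions (Et3N, cat. DMAP, toluene, 60 °C) on 7. The more acidic, non-chelated 4-OH of 7 is the one that is ionised and acylated, giving 9.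

Step 6 (carbonate-mediated methylation next to an activated aryl ester, which could be cleaved or transacylated). The fallback sets out from 7 and comes back at 10, putting the methyl ether in before the ester exists. Aldehyde 7 is mono-allylated at the non-chelated 4-OH (allyl bromide 1.05 equiv, K2CO3, acetone, rt) to 2-hydroxy-3,5,6-trimethyl-4-(prop-2-en-1-yloxy)benzaldehyde F2. Methylation (MeI, K2CO3, DMF, 50 °C) gives 2-methoxy-3,5,6-trimethyl-4-(prop-2-en-1-yloxy)benzaldehyde F3. Pd(PPh3)4 and morpholine in THF remove the allyl group to give 4-hydroxy-2-methoxy-3,5,6-trimethylbenzaldehyde F4. TFAA coupling of F4 with 3 (through 8) then gives 10 directly.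

Step 8 (second esterification, with a large acid and a formyl-deactivated phenol that has a free ring position). The fallback sets out from 3 and 11 and comes back at 16, replacing the aldehyde partner by the more nucleophilic benzyl ester. Hydrogenolysis of 3 (H2, Pd/C, EtOAc) gives 2,4-dihydroxy-3,6-dimethylbenzoic acid F5. Carboxylate alkylation (BnBr, KHCO3, DMF, rt) gives benzyl 2,4-dihydroxy-3,6-dimethylbenzoate F6. TFAA coupling of F6 with 11 (through 12) gives benzyl 4-[(4-{[2,4-bis(benzyloxy)-3,6-dimethylbenzoyl]oxy}-2-methoxy-3,5,6-trimethylbenzoyl)oxy]-2-hydroxy-3,6-dimethylbenzoate F7. Methylation (MeI, K2CO3, DMF) gives benzyl 4-[(4-{[2,4-bis(benzyloxy)-3,6-dimethylbenzoyl]oxy}-2-methoxy-3,5,6-trimethylbenzoyl)oxy]-2-methoxy-3,6-dimethylbenzoate F8. Hydrogenolysis of F8 (H2, Pd/C, EtOAc) removes all three benzyl groups and gives 16 without the late Pinnick oxidation.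

**Further compounds**
F1 | step 5 | 2,4-bis(benzyloxy)-3,6-dimethylbenzoyl chloride | O=C(Cl)c1c(OCc2ccccc2)c(C)c(OCc2ccccc2)cc1C
F2 | step 6 | 2-hydroxy-3,5,6-trimethyl-4-(prop-2-en-1-yloxy)benzaldehyde | O=Cc1c(O)c(C)c(OCC=C)c(C)c1C
F3 | step 6 | 2-methoxy-3,5,6-trimethyl-4-(prop-2-en-1-yloxy)benzaldehyde | O=Cc1c(OC)c(C)c(OCC=C)c(C)c1C
F4 | step 6 | 4-hydroxy-2-methoxy-3,5,6-trimethylbenzaldehyde | O=Cc1c(OC)c(C)c(O)c(C)c1C
F5 | step 8 | 2,4-dihydroxy-3,6-dimethylbenzoic acid | OC(=O)c1c(O)c(C)c(O)cc1C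
F6 | step 8 | benzyl 2,4-dihydroxy-3,6-dimethylbenzoate | O=C(OCc1ccccc1)c1c(O)c(C)c(O)cc1C
F7 | step 8 | benzyl 4-[(4-{[2,4-bis(benzyloxy)-3,6-dimethylbenzoyl]oxy}-2-methoxy-3,5,6-trimethylbenzoyl)oxy]-2-hydroxy-3,6-dimethylbenzoate | O=C(OCc1ccccc1)c1c(O)c(C)c(OC(=O)c2c(OC)c(C)c(OC(=O)c3c(OCc4ccccc4)c(C)c(OCc4ccccc4)cc3C)c(C)c2C)cc1C
F8 | step 8 | benzyl 4-[(4-{[2,4-bis(benzyloxy)-3,6-dimethylbenzoyl]oxy}-2-methoxy-3,5,6-trimethylbenzoyl)oxy]-2-methoxy-3,6-dimethylbenzoate | O=C(OCc1ccccc1)c1c(OC)c(C)c(OC(=O)c2c(OC)c(C)c(OC(=O)c3c(OCc4ccccc4)c(C)c(OCc4ccccc4)cc3C)c(C)c2C)cc1C
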